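## Retrosynthetic overview

- Target ⇒ one-pot annulation that makes C3a–C4 (Michael), C7–C7a (Dieckmann-type Claisen) and O1–C7a (cyclodehydration) ⇒ α-allyl-β-aryl-γ-methyl-γ-butyrolactone + 1,3-dimethoxybut-3-en-2-one (benzofuran numbering).
- Lactone ⇒ aryl 1,4-addition and enolate allylation ⇒ (R)-5-methylfuran-2(5H)-one ⇒ (R)-but-3-yn-2-ol + CO2.
- Enone ⇒ 1-methoxyvinyllithium + the Weinreb amide of methoxyacetic acid.
- Ring order: the butenolide/lactone ring comes first and serves only as a stereocontrol template, its C–O bond being cleaved later. Then, in a single operation, the six-membered carbocycle closes, followed by the dihydrofuran ring.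
- Stereocentres: C2 from the alkynol; C3 anti to the C2 methyl (conjugate addition); C3a by enolate attack anti to the aryl group; C5 by equilibration.

Assumption: enantiopure (R)-but-3-yn-2-ol, (3,4,5-trimethoxyphenyl)magnesium bromide solution, methyl vinyl ether and N,2-dimethoxy-N-methylacetamide are bought as such, and the C5-methoxy epimer trans to the 3a-allyl group is taken as the thermodynamically favoured one.

## Route

Step 1
Reactants: 1 (R)-but-3-yn-2-ol
Product: 3 (R)-4-hydroxypent-2-ynoic acid, via dilithium alkynide alkoxide 2 (not isolated)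
Conditions: n-BuLi (2.1 equiv), THF, −78 to −30 °C; CO2 (g), −78 °C to rt; 2 M HCl
Reagents that add atoms: carbon dioxide, O=C=O
Why: Double deprotonation gives the O,C-dianion 2, whose acetylide carbon is carboxylated by CO2 (carboxylation of a lithium acetylide); the carbinol stereocentre is not involved.

Step 2
Reactants: 3 (R)-4-hydroxypent-2-ynoic acid
Product: 5 (R)-5-methylfuran-2(5H)-one, via (R,Z)-4-hydroxypent-2-enoic acid 4 (not isolated)
Conditions: H2 (1 atm), Pd/CaCO3 poisoned with Pb(OAc)2, quinoline, EtOAc, rt; then TsOH·H2O (cat.), CH2Cl2, rt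
Reagents that add atoms: none
Why: Syn semi-hydrogenation on lead-poisoned palladium (Lindlar reduction) gives the (Z)-hydroxy acid 4, whose cis OH and CO2H close to the butenolide by acid-catalysed lactonisation; the stereocentre is untouched.

Step 3
Reactants: 5 (R)-5-methylfuran-2(5H)-one; 6 (3,4,5-trimethoxyphenyl)magnesium bromide; 7 allyl bromide
Product: 9 (3S,4R,5R)-5-methyl-3-(prop-2-en-1-yl)-4-(3,4,5-trimethoxyphenyl)oxolan-2-one, via bromomagnesium lactone enolate 8 (not isolated)
Conditions: 6 (1.4 equiv), CuBr·SMe2 (10 mol %), THF, −78 to −30 °C; then 7 (3 equiv), DMPU, −30 to 0 °C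
Reagents that add atoms: none
Why: Copper-catalysed conjugate addition of the aryl Grignard reagent occurs anti to the C5 methyl group, and enolate 8 is then C-allylated anti to the new aryl group (tandem conjugate addition–enolate alkylation); the C3 centre made here is planarised again in step 5.

Step 4
Reactants: 10 methyl vinyl ether; 11 N,2-dimethoxy-N-methylacetamide
Product: 13 1,3-dimethoxybut-3-en-2-one, via 1-methoxyvinyllithium 12 (not isolated)
Conditions: 10 (2 equiv), t-BuLi (1.2 equiv), THF, −78 to 0 °C; 11, −78 °C; AcOH, −78 °C to rt; used at once as a cold solution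
Reagents that add atoms: none
Why: α-Lithiation of the enol ether gives the acyl-anion equivalent 12, which adds only once to the Weinreb amide because the chelated tetrahedral adduct survives until the quench (Weinreb ketone synthesis); no stereocentre is formed.

Step 5
Reactants: 9 (3S,4R,5R)-5-methyl-3-(prop-2-en-1-yl)-4-(3,4,5-trimethoxyphenyl)oxolan-2-one; 13 1,3-dimethoxybut-3-en-2-one
Product: 17 (2R,3S,3aS,5S)-5,7-dimethoxy-2-methyl-3a-(prop-2-en-1-yl)-3-(3,4,5-trimethoxyphenyl)-3,3a,4,5-tetrahydro-1-benzofuran-6(2H)-one, via lactone lithium enolate 14 (not isolated), via Michael adduct enolate 15 (not isolated), via ring-opened diketonate 16 (not isolated)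
Conditions: LiN(i-Pr)2 (1.1 equiv), THF, −78 °C; 13 (1.3 equiv, slow addition), −78 °C to rt; then TsOH·H2O (2.5 equiv), 40 °C; then DBU (3 equiv), rt
Reagents that add atoms: none
Why: Proposed new method: enolate 14 adds to enone 13 in a Michael addition from the face anti to the neighbouring aryl group, which fixes C3a with allyl cis to aryl; the α'-methoxy ketone enolate 15 then closes the six-membered ring by a Dieckmann-type Claisen attack on the lactone carbonyl, expelling the C2 alkoxide to give diketonate 16; on acidification the freed hydroxyl adds to the C7a carbonyl and loses water to close the dihydrofuran as a vinylogous ester, and DBU equilibrates C5 through the enolate to the epimer with the methoxy group pseudo-equatorial and trans to the pseudo-axial allyl group; the closest known reaction types are the Michael–Claisen annulation of ester enolates with vinyl ketones to cyclohexane-1,3-diones and the acid-catalysed cyclodehydration of hydroxy-1,3-diketones to cyclic vinylogous esters.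

## Compound list

1 | (R)-but-3-yn-2-ol | C[C@@H](O)C#C | starting material
2 | dilithium salt of (R)-but-3-yn-2-ol (lithium alkoxide, lithium acetylide) | [Li+].[Li+].C[C@@H]([O-])C#[C-] | intermediate
3 | (R)-4-hydroxypent-2-ynoic acid | C[C@@H](O)C#CC(=O)O | intermediate
4 | (R,Z)-4-hydroxypent-2-enoic acid | C[C@@H](O)/C=C\C(=O)O | intermediate
5 | (R)-5-methylfuran-2(5H)-one | C[C@H]1OC(=O)C=C1 | intermediate
6 | (3,4,5-trimethoxyphenyl)magnesium bromide | COc1cc([Mg]Br)cc(OC)c1OC | starting material
7 | allyl bromide (3-bromoprop-1-ene) | C=CCBr | starting material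
8 | bromomagnesium (4R,5R)-5-methyl-4-(3,4,5-trimethoxyphenyl)-4,5-dihydrofuran-2-olate | Br[Mg]OC1=C[C@H](c2cc(OC)c(OC)c(OC)c2)[C@@H](C)O1 | intermediate
9 | (3S,4R,5R)-5-methyl-3-(prop-2-en-1-yl)-4-(3,4,5-trimethoxyphenyl)oxolan-2-one (aryl trans to methyl, allyl trans to aryl) | O=C1O[C@H](C)[C@@H](c2cc(OC)c(OC)c(OC)c2)[C@@H]1CC=C | intermediate
10 | methyl vinyl ether | C=COC | starting material
11 | N,2-dimethoxy-N-methylacetamide | COCC(=O)N(C)OC | starting material
12 | 1-methoxyvinyllithium | [Li]C(=C)OC | intermediate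
13 | 1,3-dimethoxybut-3-en-2-one | C=C(OC)C(=O)COC | intermediate
14 | lithium (4S,5R)-5-methyl-3-(prop-2-en-1-yl)-4-(3,4,5-trimethoxyphenyl)-4,5-dihydrofuran-2-olate | [Li+].[O-]C1=C(CC=C)[C@H](c2cc(OC)c(OC)c(OC)c2)[C@@H](C)O1 | intermediate
15 | lithium enolate of (3S,4S,5R)-3-(2,4-dimethoxy-3-oxobutyl)-5-methyl-3-(prop-2-en-1-yl)-4-(3,4,5-trimethoxyphenyl)oxolan-2-one (enolate geometry open) | [Li+].C=CC[C@@]1(CC(OC)=C([O-])COC)C(=O)O[C@H](C)[C@H]1c1cc(OC)c(OC)c(OC)c1 | intermediate
16 | lithium (6S)-6-[(1S,2R)-2-hydroxy-1-(3,4,5-trimethoxyphenyl)propyl]-2,4-dimethoxy-3-oxo-6-(prop-2-en-1-yl)cyclohex-1-en-1-olate (both C4 epimers) | [Li+].C=CC[C@]1(CC(OC)C(=O)C(OC)=C1[O-])[C@H](c1cc(OC)c(OC)c(OC)c1)[C@@H](C)O | intermediate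
17 | (2R,3S,3aS,5S)-5,7-dimethoxy-2-methyl-3a-(prop-2-en-1-yl)-3-(3,4,5-trimethoxyphenyl)-3,3a,4,5-tetrahydro-1-benzofuran-6(2H)-one | C=CC[C@@]12C[C@H](OC)C(=O)C(OC)=C1O[C@H](C)[C@H]2c1cc(OC)c(OC)c(OC)c1 | target

## Step count and risk

Total steps: 5. Longest linear sequence: 4 (steps 1, 2, 3 and 5); step 4 is a one-step side branch.

The step most likely to fail is step 5. The hindered enolate 14 may polymerise 13 or add 1,2, and the Claisen closure onto the α-quaternary lactone may stall. The fallback sets out from 9 and comes back at 17, and separates the events under Lewis-acid control. Compound 9 is converted (LiN(i-Pr)2, Me3SiCl, THF, −78 °C) into its ketene acetal trimethyl{[(4S,5R)-5-methyl-3-(prop-2-en-1-yl)-4-(3,4,5-trimethoxyphenyl)-4,5-dihydrofuran-2-yl]oxy}silane F1. F1 undergoes a TiCl4-mediated Mukaiyama–Michael addition to 13 (CH2Cl2, −78 °C, the α-methoxy ketone chelating TiCl4), again anti to the aryl group. This gives the isolated keto lactone (3S,4S,5R)-3-(2,4-dimethoxy-3-oxobutyl)-5-methyl-3-(prop-2-en-1-yl)-4-(3,4,5-trimethoxyphenyl)oxolan-2-one F2. F2 is then cyclised in a separate operation (t-BuOK, THF, 0 °C to rt; then TsOH·H2O; then DBU) to 17.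

The second is step 3. The magnesium enolate 8 may resist allylation, or the Grignard reagent may attack the lactone carbonyl. The fallback sets out from 5 and comes back at 9. Rhodium-catalysed conjugate addition of (3,4,5-trimethoxyphenyl)boronic acid ([Rh(cod)Cl]2, KOH, dioxane/H2O, 50 °C), anti to the methyl group, gives (4R,5R)-5-methyl-4-(3,4,5-trimethoxyphenyl)oxolan-2-one F3. F3 is deprotonated with LiN(SiMe3)2 (THF, −78 °C) and alkylated with 7, anti to the aryl group, to give 9.

The third is step 4. The basic vinyllithium 12 may enolise the α-methoxy amide 11 instead of adding, and 13 polymerises easily. The fallback sets out from 10 and comes back at 13. Compound 10 is lithiated as before and added to methoxyacetaldehyde (THF, −78 °C), where addition outruns enolisation, to give 1,3-dimethoxybut-3-en-2-ol F4. F4 is oxidised with Dess–Martin periodinane/NaHCO3 (or MnO2) in CH2Cl2 to 13, again used at once in solution.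

Further compounds
F1 | step 5 | trimethyl{[(4S,5R)-5-methyl-3-(prop-2-en-1-yl)-4-(3,4,5-trimethoxyphenyl)-4,5-dihydrofuran-2-yl]oxy}silane | C[Si](C)(C)OC1=C(CC=C)[C@H](c2cc(OC)c(OC)c(OC)c2)[C@@H](C)O1
F2 | step 5 | (3S,4S,5R)-3-(2,4-dimethoxy-3-oxobutyl)-5-methyl-3-(prop-2-en-1-yl)-4-(3,4,5-trimethoxyphenyl)oxolan-2-one | C=CC[C@@]1(CC(OC)C(=O)COC)C(=O)O[C@H](C)[C@H]1c1cc(OC)c(OC)c(OC)c1
F3 | step 3 | (4R,5R)-5-methyl-4-(3,4,5-trimethoxyphenyl)oxolan-2-one | O=C1C[C@H](c2cc(OC)c(OC)c(OC)c2)[C@@H](C)O1
F4 | step 4 | 1,3-dimethoxybut-3-en-2-ol | C=C(OC)C(O)COC
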